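Cuts: first the two ring-B O–benzyl bonds, then three bonds of the pyranone ring C (C4a–C4, C4–C3, O1–C2). This leaves an iodinated ring-A arene, CO (as C4=O) and a ring-B arylacetylene (C2 and C3).
Enabling feature: ring A (C4a, C5–C8, C8a) is a 2,4-dimethoxyphloroglucinol with a mirror plane through C4a and C7. Its single free CH (future C4a) sits between two equivalent oxygens (future O1 and 5-OH), so iodination has one site, either oxygen may close ring C, and only the C4 carbonyl carbon is missing.
Forward: rings A and B are bought as arenes. Ring A is dressed by dibromination, double methoxylation, iodination and a benzyl-to-acetyl swap; ring B by benzylation and aldehyde-to-alkyne homologation.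
Ring C arises last, in one Pd-catalysed three-component operation that also joins the fragments; hydrogenolysis then frees the catechol.
Stereochemistry: nothing to set, since the target has no stereocentre and its only non-benzenoid C=C (C2=C3) is endocyclic.
Key step: step 8

Remark on the chemistry: the target carries no stereogenic element, so the compound drawn is its only stereoisomer and no enantioselective step is called for.

Step 1
Reactants: 1 1,3,5-tris(benzyloxy)benzene
Product: 2 1,3,5-tris(benzyloxy)-2,4-dibromobenzene
Conditions: NBS (2.05 equiv), MeCN/CH2Cl2, 0 °C to rt, dark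
Reagents that add atoms: N-bromosuccinimide, O=C1CCC(=O)N1Br
Why: Electrophilic aromatic bromination of a ring whose three CH positions are each activated by three alkoxy groups; every bromine that enters slows the next substitution by its bulk and inductive pull, so two equivalents of NBS in a polar medium in the dark should stop at the dibromide and leave the benzylic CH2 groups alone.

Step 2
Reactants: 2 1,3,5-tris(benzyloxy)-2,4-dibromobenzene
Product: 3 1,3,5-tris(benzyloxy)-2,4-dimethoxybenzene
Conditions: NaOMe (30% in MeOH, 10 equiv), CuBr (0.5 equiv), DMF, 110 °C, N2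
Reagents that add atoms: sodium methoxide, C[O-].[Na+]
Why: Ullmann-type copper-mediated methoxylation, a reaction well established for aryl bromides flanked by two oxygen substituents in phloroglucinol-derived rings, should replace both bromines while the benzyl ethers tolerate methoxide.

Step 3
Reactants: 3 1,3,5-tris(benzyloxy)-2,4-dimethoxybenzene
Product: 4 1,3,5-tris(benzyloxy)-2-iodo-4,6-dimethoxybenzene
Conditions: NIS (1.1 equiv), MeCN, 0 °C to rt, dark
Reagents that add atoms: N-iodosuccinimide, O=C1CCC(=O)N1I
Why: Electrophilic aromatic iodination with NIS can only strike the single remaining ring CH, which is ortho, ortho and para to the three benzyloxy groups, so neither regiochemistry nor over-iodination is an issue.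

Step 4
Reactants: 4 1,3,5-tris(benzyloxy)-2-iodo-4,6-dimethoxybenzene
Product: 5 2-iodo-4,6-dimethoxybenzene-1,3,5-triol
Conditions: BCl3 (1 M in CH2Cl2, 6 equiv), pentamethylbenzene (9 equiv), CH2Cl2, −78 °C; MeOH/CHCl3 quench at −78 °C, degassed water wash; crude product used at once
Reagents that add atoms: none
Why: Lewis-acid debenzylation with BCl3 and pentamethylbenzene as a non-basic cation scavenger cleaves aryl benzyl ethers at −78 °C much faster than aryl methyl ethers, traps the benzyl cation before it can alkylate the ring, and, unlike hydrogenolysis, leaves the C–I bond intact.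

Step 5
Reactants: 5 2-iodo-4,6-dimethoxybenzene-1,3,5-triol
Product: 6 2-iodo-4,6-dimethoxybenzene-1,3,5-triyl triacetate
Conditions: Ac2O (6 equiv), pyridine, DMAP (cat.), CH2Cl2, 0 °C to rt, Ar
Reagents that add atoms: acetic anhydride, CC(=O)OC(C)=O
Why: DMAP-catalysed O-acetylation caps all three phenols, which turns the oxidation-prone iodotriol into a storable compound and lowers the electron density at the C–I bond ahead of the palladium step.

Step 6
Reactants: 7 3,4-dihydroxy-5-methoxybenzaldehyde (5-hydroxyvanillin)
Product: 8 3,4-bis(benzyloxy)-5-methoxybenzaldehyde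
Conditions: BnBr (2.4 equiv), K2CO3 (3 equiv), DMF, 60 °C
Reagents that add atoms: benzyl bromide, BrCc1ccccc1
Why: Williamson ether synthesis on both catechol hydroxyls; the aldehyde and the methyl ether are inert to K2CO3 and BnBr, and benzyl is chosen because it survives amine, Pd(0) and CO and leaves in one neutral final step.

Step 7
Reactants: 8 3,4-bis(benzyloxy)-5-methoxybenzaldehyde
Product: 9 1,2-bis(benzyloxy)-5-ethynyl-3-methoxybenzene
Conditions: dimethyl (1-diazo-2-oxopropyl)phosphonate (1.3 equiv), K2CO3 (2 equiv), MeOH/THF, 0 °C to rt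
Reagents that add atoms: dimethyl (1-diazo-2-oxopropyl)phosphonate, COP(=O)(OC)C(=[N+]=[N-])C(C)=O
Why: Ohira–Bestmann variant of the Seyferth–Gilbert homologation: methanolysis of the reagent gives the diazomethylphosphonate anion, which adds to the non-enolisable aldehyde, and loss of phosphate and N2 with a 1,2-hydrogen shift gives the terminal alkyne under conditions harmless to benzyl ethers.

Step 8
Reactants: 6 2-iodo-4,6-dimethoxybenzene-1,3,5-triyl triacetate; 9 1,2-bis(benzyloxy)-5-ethynyl-3-methoxybenzene; 10 carbon monoxide
Product: 13 2-[3,4-bis(benzyloxy)-5-methoxyphenyl]-5,7-dihydroxy-6,8-dimethoxy-4H-chromen-4-one, via ynone triacetate 11 (not isolated), via enaminone triol 12 (not isolated)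
Conditions: PdCl2(PPh3)2 (5 mol %), dppp (5 mol %), thiourea (5 mol %), CO (1 atm, balloon), degassed Et2NH (solvent), 40 to 60 °C; 1 M HCl work-up
Reagents that add atoms: carbon monoxide (compound 10), [C-]#[O+]; diethylamine, CCNCC (its atoms stand only in intermediate 12 and leave again on ring closure)
Why: Pd(0) should insert into the C–I bond of 6, whose three acetates keep the ring less electron-rich than a phenoxide would be, CO insertion gives the aroyl-palladium, and copper-free coupling with the amine-deprotonated alkyne 9 forms C4a–C4 and C4–C3 and releases ynone 11. Diethylamine then adds to the alkyne carbon that becomes C2 and aminolyses all three acetates, giving enaminone 12. One freed ortho phenol attacks C2 and expels the amine by addition–elimination, which forms O1–C2 and closes the pyranone ring C in the 6-endo-trig mode. The closest known reaction type is the Pd-catalysed carbonylative Sonogashira annulation of o-iodophenols or their acetates with terminal arylacetylenes in a secondary amine, applied here to a more crowded and more oxygenated iodide. No stereocentre is created; the step needs flavone (6-endo) rather than aurone (5-exo) closure, secured by passage through the enaminone in which only C2 is electrophilic, and CO uptake ahead of direct alkynylation, favoured by CO saturation and the absence of copper. The choice between the two ortho oxygens is void because the mirror plane of ring A through C4a and C7 makes them equivalent, so either closure gives 13 and the other oxygen ends as the hydrogen-bonded 5-OH.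

Step 9
Reactants: 13 2-[3,4-bis(benzyloxy)-5-methoxyphenyl]-5,7-dihydroxy-6,8-dimethoxy-4H-chromen-4-one
Product: 14 2-(3,4-dihydroxy-5-methoxyphenyl)-5,7-dihydroxy-6,8-dimethoxy-4H-chromen-4-one (5,7,3',4'-tetrahydroxy-6,8,5'-trimethoxyflavone)
Conditions: H2 (1 atm), 10% Pd/C, THF/MeOH, rt
Reagents that add atoms: none
Why: Catalytic hydrogenolysis of the two aryl benzyl ethers under one atmosphere of hydrogen is fast, while methyl ethers, free phenols and the conjugated C2=C3 bond of the vinylogous-ester pyranone are normally untouched if the reaction is stopped at full debenzylation.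

Compound list
1 | 1,3,5-tris(benzyloxy)benzene | c1c(OCc2ccccc2)cc(OCc2ccccc2)cc1OCc1ccccc1 | starting material
2 | 1,3,5-tris(benzyloxy)-2,4-dibromobenzene | Brc1c(OCc2ccccc2)cc(OCc2ccccc2)c(Br)c1OCc1ccccc1 | intermediate
3 | 1,3,5-tris(benzyloxy)-2,4-dimethoxybenzene | COc1c(OCc2ccccc2)cc(OCc2ccccc2)c(OC)c1OCc1ccccc1 | intermediate
4 | 1,3,5-tris(benzyloxy)-2-iodo-4,6-dimethoxybenzene | COc1c(OCc2ccccc2)c(I)c(OCc2ccccc2)c(OC)c1OCc1ccccc1 | intermediate
5 | 2-iodo-4,6-dimethoxybenzene-1,3,5-triol | COc1c(O)c(I)c(O)c(OC)c1O | intermediate
6 | 2-iodo-4,6-dimethoxybenzene-1,3,5-triyl triacetate | COc1c(OC(C)=O)c(I)c(OC(C)=O)c(OC)c1OC(C)=O | intermediate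
7 | 3,4-dihydroxy-5-methoxybenzaldehyde (5-hydroxyvanillin) | COc1cc(C=O)cc(O)c1O | starting material
8 | 3,4-bis(benzyloxy)-5-methoxybenzaldehyde | COc1cc(C=O)cc(OCc2ccccc2)c1OCc1ccccc1 | intermediate
9 | 1,2-bis(benzyloxy)-5-ethynyl-3-methoxybenzene | COc1cc(C#C)cc(OCc2ccccc2)c1OCc1ccccc1 | intermediate
10 | carbon monoxide | [C-]#[O+] | starting material
11 | 2-{3-[3,4-bis(benzyloxy)-5-methoxyphenyl]prop-2-ynoyl}-4,6-dimethoxybenzene-1,3,5-triyl triacetate (ynone triacetate) | COc1cc(C#CC(=O)c2c(OC(C)=O)c(OC)c(OC(C)=O)c(OC)c2OC(C)=O)cc(OCc2ccccc2)c1OCc1ccccc1 | intermediate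
12 | (E)-3-[3,4-bis(benzyloxy)-5-methoxyphenyl]-3-(diethylamino)-1-(2,4,6-trihydroxy-3,5-dimethoxyphenyl)prop-2-en-1-one (enaminone triol) | CCN(CC)/C(=C/C(=O)c1c(O)c(OC)c(O)c(OC)c1O)c1cc(OC)c(OCc2ccccc2)c(OCc2ccccc2)c1 | intermediate
13 | 2-[3,4-bis(benzyloxy)-5-methoxyphenyl]-5,7-dihydroxy-6,8-dimethoxy-4H-chromen-4-one | COc1cc(-c2cc(=O)c3c(O)c(OC)c(O)c(OC)c3o2)cc(OCc2ccccc2)c1OCc1ccccc1 | intermediate
14 | 5,7,3',4'-tetrahydroxy-6,8,5'-trimethoxyflavone | COc1cc(-c2cc(=O)c3c(O)c(OC)c(O)c(OC)c3o2)cc(O)c1O | target

Total step count: 9.
Longest linear sequence: 7 steps (steps 1, 2, 3, 4, 5, 8, 9, from 1). The ring-B branch adds steps 6 and 7.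

Steps most likely to fail

Step 8. Oxidative addition into the doubly ortho-substituted, electron-rich C–I bond may be too slow, so that aminolysis of the acetates and reductive loss of iodine run ahead of it. The aroyl-palladium may also be intercepted by diethylamine (aminocarbonylation), or the alkyne may couple without taking up CO. The fallback drops palladium and CO for the chalcone route; it sets out from iodide 4, with aldehyde 8 as ring-B partner, and comes back at target 14. Iodine–magnesium exchange on 4 (i-PrMgCl·LiCl, THF, −20 to 0 °C) and acylation with N-methoxy-N-methylacetamide should give 1-[2,4,6-tris(benzyloxy)-3,5-dimethoxyphenyl]ethan-1-one F1. One equivalent of BCl3 (CH2Cl2, −78 °C), held by chelation to the ketone, should remove one of the two equivalent ortho benzyl groups and give 1-[2,4-bis(benzyloxy)-6-hydroxy-3,5-dimethoxyphenyl]ethan-1-one F2. Claisen–Schmidt condensation of F2 with 8 (KOH, EtOH, rt) should give (E)-1-[2,4-bis(benzyloxy)-6-hydroxy-3,5-dimethoxyphenyl]-3-[3,4-bis(benzyloxy)-5-methoxyphenyl]prop-2-en-1-one F3. Oxidative cyclisation (cat. I2, DMSO, 120 °C) should then close ring C to 5,7-bis(benzyloxy)-2-[3,4-bis(benzyloxy)-5-methoxyphenyl]-6,8-dimethoxy-4H-chromen-4-one F4. Hydrogenolysis under the conditions of step 9 removes all four benzyl groups and gives 14.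

Step 2. Hydrodebromination may compete with C–O bond formation at the crowded bromides, the reaction may stall after the first substitution, and methoxide may attack a benzylic carbon at the temperature needed. The fallback puts in the oxygens by borylation and oxidation instead of copper-mediated substitution; it sets out from 2 and comes back at 3. Bromine–lithium exchange and borylation, one bromine after the other in the same flask (n-BuLi then B(OiPr)3, THF, −78 °C, twice; dilute acid), should give [2,4,6-tris(benzyloxy)benzene-1,3-diyl]diboronic acid F5. This is oxidised without storage (H2O2, NaOH, THF, 0 °C) to 2,4,6-tris(benzyloxy)benzene-1,3-diol F6. Double O-methylation (MeI, K2CO3, DMF, rt) then gives 3.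

Step 4. Acid-induced protodeiodination of the very electron-rich ring on quenching, cleavage of the crowded methyl ethers by the Lewis acid, and air oxidation of the free triol may all erode the step. The fallback reverses the order of deprotection and halogenation; it sets out from 3 and comes back at 5. Hydrogenolysis of 3 before any iodine is present (H2, Pd/C, EtOAc/MeOH, rt) should give 2,4-dimethoxybenzene-1,3,5-triol F7. Its only free CH is then iodinated under buffered, acid-free conditions (I2, NaHCO3, THF/H2O, 0 °C) to give 5, which is acetylated at once as in step 5.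

Further compounds
F1 | step 8 | 1-[2,4,6-tris(benzyloxy)-3,5-dimethoxyphenyl]ethan-1-one | CC(=O)c1c(OCc2ccccc2)c(OC)c(OCc2ccccc2)c(OC)c1OCc1ccccc1
F2 | step 8 | 1-[2,4-bis(benzyloxy)-6-hydroxy-3,5-dimethoxyphenyl]ethan-1-one | CC(=O)c1c(O)c(OC)c(OCc2ccccc2)c(OC)c1OCc1ccccc1
F3 | step 8 | (E)-1-[2,4-bis(benzyloxy)-6-hydroxy-3,5-dimethoxyphenyl]-3-[3,4-bis(benzyloxy)-5-methoxyphenyl]prop-2-en-1-one | COc1cc(/C=C/C(=O)c2c(O)c(OC)c(OCc3ccccc3)c(OC)c2OCc2ccccc2)cc(OCc2ccccc2)c1OCc1ccccc1
F4 | step 8 | 5,7-bis(benzyloxy)-2-[3,4-bis(benzyloxy)-5-methoxyphenyl]-6,8-dimethoxy-4H-chromen-4-one | COc1cc(-c2cc(=O)c3c(OCc4ccccc4)c(OC)c(OCc4ccccc4)c(OC)c3o2)cc(OCc2ccccc2)c1OCc1ccccc1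
F5 | step 2 | [2,4,6-tris(benzyloxy)benzene-1,3-diyl]diboronic acid | OB(O)c1c(OCc2ccccc2)cc(OCc2ccccc2)c(B(O)O)c1OCc1ccccc1
F6 | step 2 | 2,4,6-tris(benzyloxy)benzene-1,3-diol | Oc1c(OCc2ccccc2)cc(OCc2ccccc2)c(O)c1OCc1ccccc1
F7 | step 4 | 2,4-dimethoxybenzene-1,3,5-triol | COc1c(O)cc(O)c(OC)c1O
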